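**Plan**
- Retrosynthetic cuts, in order: O1–C2 of the dihydrofuran ring (giving an open (S)-1,2-diarylpropyl ester in which C2 is still a CH2); the C5–vinyl bond of the enal; the isovalerate C–O bond; the C2–C3 bond (enolate benzylation); the carbon next to C3 is traced through an arylacetic acid back to an allyl group placed on ring A by Claisen rearrangement.
- Forward order: 4-bromo-2-methoxyphenol is built into the ring A arylacetic acid, ring B is joined by alkylation, the acyl carbon is reduced and esterified, the enal is installed, both phenols are freed, and the five-membered ring is closed last.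
- Enabling feature: ring B has a free 4-OH para to C2, so the C2 methylene is the vinylogous position of a phenol and can be dehydrogenated to a p-quinone methide; O1 on C7a of ring A sits ortho to C3a, four atoms from C2, so conjugate addition closes O1–C2.
- Stereochemistry: C3 (S) comes from the oxazolidinone-controlled alkylation; C2 (R) is created in the ring closure, trans to the C3 substituent, under control of C3.

Key step: step 12

Remark: positions follow 2,3-dihydrobenzofuran numbering (O1, C2, C3, C3a, C4–C7, C7a); ring A is the benzo ring, ring B the 4-hydroxy-3-methoxyphenyl ring; the target is read as the trans (2R,3S) isomer.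

**Step 1**
Reactants: 1 4-bromo-2-methoxyphenol; 2 allyl bromide
Product: 3 1-(allyloxy)-4-bromo-2-methoxybenzene
Conditions: K2CO3, acetone, reflux
Reagents that add atoms: none
Why: Williamson etherification, in which the phenoxide displaces the allylic bromide (SN2) and no stereocenter is formed.

**Step 2**
Reactants: 3 1-(allyloxy)-4-bromo-2-methoxybenzene
Product: 5 2-allyl-4-bromo-6-methoxyphenol, via dienone 4 (not isolated)
Conditions: N,N-diethylaniline, 195 °C, sealed tube
Reagents that add atoms: none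
Why: aromatic Claisen rearrangement ([3,3]) delivers the allyl group to the only ortho carbon that bears hydrogen (the other carries OMe, the para carbon Br), and dienone 4 tautomerizes to the phenol.

**Step 3**
Reactants: 5 2-allyl-4-bromo-6-methoxyphenol; 6 benzyl bromide
Product: 7 1-allyl-2-(benzyloxy)-5-bromo-3-methoxybenzene
Conditions: K2CO3, DMF, 50 °C
Reagents that add atoms: none
Why: Williamson benzylation protects the phenol against ozone, enolate base and hydride in the following steps.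

**Step 4**
Reactants: 7 1-allyl-2-(benzyloxy)-5-bromo-3-methoxybenzene
Product: 10 2-[2-(benzyloxy)-5-bromo-3-methoxyphenyl]acetic acid, via ozonide 8 (not isolated), via arylacetaldehyde 9 (not isolated)
Conditions: O3, CH2Cl2, −78 °C; Me2S, −78 °C to rt; then NaClO2, NaH2PO4, 2-methyl-2-butene, tBuOH/H2O, 0 °C to rt
Reagents that add atoms: ozone O=[O+][O-]; sodium chlorite [Na+].[O-]Cl=O
Why: ozonolysis of the terminal alkene, which should react much faster than the brominated dialkoxyarene at −78 °C, is followed directly by Pinnick oxidation of the enolizable aldehyde with 2-methyl-2-butene as hypochlorite scavenger.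

**Step 5**
Reactants: 10 2-[2-(benzyloxy)-5-bromo-3-methoxyphenyl]acetic acid; 11 (S)-4-benzyl-2-oxazolidinone
Product: 13 (S)-4-benzyl-3-{2-[2-(benzyloxy)-5-bromo-3-methoxyphenyl]acetyl}oxazolidin-2-one, via mixed anhydride 12 (not isolated)
Conditions: PivCl, Et3N, THF, −20 °C; then 11, LiCl, −20 °C to rt
Reagents that add atoms: none
Why: N-acylation of the oxazolidinone through the pivaloyl mixed anhydride, which is attacked at the less hindered arylacetyl carbonyl.

**Step 6**
Reactants: 14 4-(benzyloxy)-3-methoxybenzyl alcohol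
Product: 15 4-(benzyloxy)-3-methoxybenzyl bromide
Conditions: PBr3, Et2O, 0 °C
Reagents that add atoms: phosphorus tribromide BrP(Br)Br
Why: bromination of the benzylic alcohol through its phosphite ester (SN2 by bromide), the bromide being used without storage.

**Step 7**
Reactants: 13 (S)-4-benzyl-3-{2-[2-(benzyloxy)-5-bromo-3-methoxyphenyl]acetyl}oxazolidin-2-one; 15 4-(benzyloxy)-3-methoxybenzyl bromide
Product: 17 (S)-4-benzyl-3-{(S)-2-[2-(benzyloxy)-5-bromo-3-methoxyphenyl]-3-[4-(benzyloxy)-3-methoxyphenyl]propanoyl}oxazolidin-2-one, via sodium enolate 16 (not isolated)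
Conditions: NaN(SiMe3)2, THF, −78 °C; then 15, −78 to −40 °C
Reagents that add atoms: none
Why: Evans alkylation, in which the chelated sodium (Z)-enolate is attacked by the benzylic bromide on the face opposite the C4 benzyl group of the auxiliary, setting the (S) configuration of the carbon that becomes C3.

**Step 8**
Reactants: 17 (S)-4-benzyl-3-{(S)-2-[2-(benzyloxy)-5-bromo-3-methoxyphenyl]-3-[4-(benzyloxy)-3-methoxyphenyl]propanoyl}oxazolidin-2-one
Product: 18 (S)-2-[2-(benzyloxy)-5-bromo-3-methoxyphenyl]-3-[4-(benzyloxy)-3-methoxyphenyl]propan-1-ol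
Conditions: LiBH4, H2O (1 equiv), Et2O, 0 °C
Reagents that add atoms: none
Why: reductive cleavage of the N-acyloxazolidinone by hydride attack at the exocyclic carbonyl, the aldehyde being reduced as it forms so that the α-aryl stereocenter is not exposed to enolization, while the aryl bromide and benzyl ethers are inert.

**Step 9**
Reactants: 18 (S)-2-[2-(benzyloxy)-5-bromo-3-methoxyphenyl]-3-[4-(benzyloxy)-3-methoxyphenyl]propan-1-ol; 19 isovaleryl chloride
Product: 20 (S)-2-[2-(benzyloxy)-5-bromo-3-methoxyphenyl]-3-[4-(benzyloxy)-3-methoxyphenyl]propyl 3-methylbutanoate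
Conditions: pyridine, DMAP (cat.), CH2Cl2, 0 °C to rt
Reagents that add atoms: none
Why: DMAP-catalysed acylation of the primary alcohol (nucleophilic acyl substitution), which does not involve the stereocenter.

**Step 10**
Reactants: 20 (S)-2-[2-(benzyloxy)-5-bromo-3-methoxyphenyl]-3-[4-(benzyloxy)-3-methoxyphenyl]propyl 3-methylbutanoate; 21 acrolein diethyl acetal
Product: 23 (S)-2-{2-(benzyloxy)-3-methoxy-5-[(E)-3-oxoprop-1-enyl]phenyl}-3-[4-(benzyloxy)-3-methoxyphenyl]propyl 3-methylbutanoate, via diethyl acetal 22 (not isolated)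
Conditions: Pd(OAc)2 (3 mol %), nBu4NOAc, K2CO3, KCl, DMF, 90 °C; then 2 M HCl, THF, rt
Reagents that add atoms: water O
Why: Heck reaction, in which zerovalent palladium inserts into the unhindered C–Br bond, syn insertion into the vinyl acetal and β-hydride elimination of the benzylic rather than the acetal hydrogen (favoured by the acetate and chloride additives) give the (E)-alkene, and acid hydrolysis unmasks the enal.

**Step 11**
Reactants: 23 (S)-2-{2-(benzyloxy)-3-methoxy-5-[(E)-3-oxoprop-1-enyl]phenyl}-3-[4-(benzyloxy)-3-methoxyphenyl]propyl 3-methylbutanoate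
Product: 24 (S)-2-{2-hydroxy-3-methoxy-5-[(E)-3-oxoprop-1-enyl]phenyl}-3-(4-hydroxy-3-methoxyphenyl)propyl 3-methylbutanoate
Conditions: BCl3 (1 M in CH2Cl2), pentamethylbenzene, CH2Cl2, −78 °C; MeOH quench at −78 °C
Reagents that add atoms: none
Why: Lewis acid-mediated cleavage of both aryl benzyl ethers with pentamethylbenzene as a non-basic benzyl cation scavenger (Friedel–Crafts capture), at a temperature at which the methyl ethers, the ester and the enal should not be attacked.

**Step 12**
Reactants: 24 (S)-2-{2-hydroxy-3-methoxy-5-[(E)-3-oxoprop-1-enyl]phenyl}-3-(4-hydroxy-3-methoxyphenyl)propyl 3-methylbutanoate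
Product: 26 [(2R,3S)-2-(4-hydroxy-3-methoxyphenyl)-7-methoxy-5-[(E)-3-oxoprop-1-enyl]-2,3-dihydrobenzofuran-3-yl]methyl 3-methylbutanoate, via quinone methide 25 (not isolated)
Conditions: DDQ (1.05 equiv), 1,4-dioxane/CH2Cl2, 0 °C to rt, dark; aq. NaHCO3 work-up
Reagents that add atoms: none
Why: DDQ forms a charge-transfer complex with ring B, the only ring that is a 4-alkylphenol, and removes hydride from the C2 methylene para to the free 4-OH (then the proton of that OH) to give p-quinone methide 25 and DDQH2, after which the ring A hydroxyl on C7a adds to the methide carbon to form O1–C2 and rearomatize ring B. The closest known reaction type is the quinone dehydrogenation of 4-alkylphenols to quinone methides with capture by an oxygen nucleophile, in its intramolecular form the DDQ oxidative cyclization of 2'-hydroxyisoflavans to pterocarpans, which makes the same benzylic aryl ether within a dihydrobenzofuran ring. The five-membered ring closes in the 5-exo-trig mode, since O1 attacks the exocyclic methide carbon and the C=C that is consumed lies outside the new ring. C2 is created here under control of the neighbouring C3 stereocenter: in the envelope-shaped transition state the ring B dienone and the C3 acyloxymethyl group take opposite faces, and because the p-hydroxybenzyl aryl ether can reopen to 25 in the presence of acidic DDQH2 the trans (2R,3S) isomer is also the equilibrium product, while C3 itself stays untouched as long as ring closure outruns loss of its proton. The step needs oxidation at the ring B benzylic CH2 in preference to ring A, C3–H and the product, which should be secured by the electron-withdrawing propenal group para to the ring A hydroxyl (which has no benzylic hydrogen para to it), by the free para-OH of ring B, and by the use of one equivalent of oxidant at low temperature.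

**Compound list**

1 | 4-bromo-2-methoxyphenol | COc1cc(Br)ccc1O | starting material
2 | allyl bromide | C=CCBr | starting material
3 | 1-(allyloxy)-4-bromo-2-methoxybenzene | COc1cc(Br)ccc1OCC=C | intermediate
4 | 6-allyl-4-bromo-2-methoxycyclohexa-2,4-dien-1-one | COC1=CC(Br)=CC(CC=C)C1=O | intermediate
5 | 2-allyl-4-bromo-6-methoxyphenol | COc1cc(Br)cc(CC=C)c1O | intermediate
6 | benzyl bromide | BrCc1ccccc1 | starting material
7 | 1-allyl-2-(benzyloxy)-5-bromo-3-methoxybenzene | COc1cc(Br)cc(CC=C)c1OCc1ccccc1 | intermediate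
8 | 3-{[2-(benzyloxy)-5-bromo-3-methoxyphenyl]methyl}-1,2,4-trioxolane | COc1cc(Br)cc(CC2OCOO2)c1OCc1ccccc1 | intermediate
9 | 2-[2-(benzyloxy)-5-bromo-3-methoxyphenyl]acetaldehyde | COc1cc(Br)cc(CC=O)c1OCc1ccccc1 | intermediate
10 | 2-[2-(benzyloxy)-5-bromo-3-methoxyphenyl]acetic acid | COc1cc(Br)cc(CC(=O)O)c1OCc1ccccc1 | intermediate
11 | (S)-4-benzyl-2-oxazolidinone | O=C1N[C@@H](Cc2ccccc2)CO1 | starting material
12 | 2-[2-(benzyloxy)-5-bromo-3-methoxyphenyl]acetic pivalic anhydride | COc1cc(Br)cc(CC(=O)OC(=O)C(C)(C)C)c1OCc1ccccc1 | intermediate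
13 | (S)-4-benzyl-3-{2-[2-(benzyloxy)-5-bromo-3-methoxyphenyl]acetyl}oxazolidin-2-one | COc1cc(Br)cc(CC(=O)N2C(=O)OC[C@@H]2Cc2ccccc2)c1OCc1ccccc1 | intermediate
14 | 4-(benzyloxy)-3-methoxybenzyl alcohol | COc1cc(CO)ccc1OCc1ccccc1 | starting material
15 | 4-(benzyloxy)-3-methoxybenzyl bromide | COc1cc(CBr)ccc1OCc1ccccc1 | intermediate
16 | sodium (Z)-enolate of 13 | [Na+].[O-]/C(=C\c1cc(Br)cc(OC)c1OCc1ccccc1)N1C(=O)OC[C@@H]1Cc1ccccc1 | intermediate
17 | (S)-4-benzyl-3-{(S)-2-[2-(benzyloxy)-5-bromo-3-methoxyphenyl]-3-[4-(benzyloxy)-3-methoxyphenyl]propanoyl}oxazolidin-2-one | COc1cc(C[C@H](C(=O)N2C(=O)OC[C@@H]2Cc2ccccc2)c2cc(Br)cc(OC)c2OCc2ccccc2)ccc1OCc1ccccc1 | intermediate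
18 | (S)-2-[2-(benzyloxy)-5-bromo-3-methoxyphenyl]-3-[4-(benzyloxy)-3-methoxyphenyl]propan-1-ol | COc1cc(C[C@H](CO)c2cc(Br)cc(OC)c2OCc2ccccc2)ccc1OCc1ccccc1 | intermediate
19 | isovaleryl chloride | CC(C)CC(=O)Cl | starting material
20 | (S)-2-[2-(benzyloxy)-5-bromo-3-methoxyphenyl]-3-[4-(benzyloxy)-3-methoxyphenyl]propyl 3-methylbutanoate | COc1cc(C[C@H](COC(=O)CC(C)C)c2cc(Br)cc(OC)c2OCc2ccccc2)ccc1OCc1ccccc1 | intermediate
21 | acrolein diethyl acetal | C=CC(OCC)OCC | starting material
22 | (S)-2-{2-(benzyloxy)-5-[(E)-3,3-diethoxyprop-1-enyl]-3-methoxyphenyl}-3-[4-(benzyloxy)-3-methoxyphenyl]propyl 3-methylbutanoate | COc1cc(C[C@H](COC(=O)CC(C)C)c2cc(/C=C/C(OCC)OCC)cc(OC)c2OCc2ccccc2)ccc1OCc1ccccc1 | intermediate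
23 | (S)-2-{2-(benzyloxy)-3-methoxy-5-[(E)-3-oxoprop-1-enyl]phenyl}-3-[4-(benzyloxy)-3-methoxyphenyl]propyl 3-methylbutanoate | COc1cc(C[C@H](COC(=O)CC(C)C)c2cc(/C=C/C=O)cc(OC)c2OCc2ccccc2)ccc1OCc1ccccc1 | intermediate
24 | (S)-2-{2-hydroxy-3-methoxy-5-[(E)-3-oxoprop-1-enyl]phenyl}-3-(4-hydroxy-3-methoxyphenyl)propyl 3-methylbutanoate | COc1cc(C[C@H](COC(=O)CC(C)C)c2cc(/C=C/C=O)cc(OC)c2O)ccc1O | intermediate
25 | (S)-2-{2-hydroxy-3-methoxy-5-[(E)-3-oxoprop-1-enyl]phenyl}-3-(3-methoxy-4-oxocyclohexa-2,5-dien-1-ylidene)propyl 3-methylbutanoate | COC1=CC(=C[C@H](COC(=O)CC(C)C)c2cc(/C=C/C=O)cc(OC)c2O)C=CC1=O | intermediate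
26 | [(2R,3S)-2-(4-hydroxy-3-methoxyphenyl)-7-methoxy-5-[(E)-3-oxoprop-1-enyl]-2,3-dihydrobenzofuran-3-yl]methyl 3-methylbutanoate | COc1cc([C@@H]2Oc3c(OC)cc(/C=C/C=O)cc3[C@H]2COC(=O)CC(C)C)ccc1O | target

**Step count and risks**

Total steps: 12. Longest linear sequence: 11 (steps 1–5 and 7–12; step 6 is a one-step side branch).

Step 12 (key ring closure). What may go wrong:
- a second hydride abstraction at C2 of the product followed by loss of the C3 proton, which aromatizes the new ring to a benzofuran;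
- loss of the C3 proton from the quinone methide to a stilbene before O1 adds, which erases C3;
- oxidation starting at ring A.

The fallback sets out from 10 and comes back at 25. It brings in the benzylic oxygen by an aldol reaction, so that the quinone methide arises by loss of water and no oxidant meets the product.
- Acid 10 is coupled through mixed anhydride 12 with (R)-4-benzyl-2-oxazolidinone to give (R)-4-benzyl-3-{2-[2-(benzyloxy)-5-bromo-3-methoxyphenyl]acetyl}oxazolidin-2-one F1. The enantiomeric auxiliary is needed because the boron aldol uses the enolate face opposite to that of the chelated alkylation.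
- Bu2BOTf and iPr2NEt (CH2Cl2, −78 °C) give the dibutylboron (Z)-enolate of F1 F2. It adds 4-(benzyloxy)-3-methoxybenzaldehyde in an Evans syn-aldol reaction to give (R)-4-benzyl-3-{(2R,3R)-2-[2-(benzyloxy)-5-bromo-3-methoxyphenyl]-3-[4-(benzyloxy)-3-methoxyphenyl]-3-hydroxypropanoyl}oxazolidin-2-one F3.
- LiBH4 gives (1R,2S)-2-[2-(benzyloxy)-5-bromo-3-methoxyphenyl]-1-[4-(benzyloxy)-3-methoxyphenyl]propane-1,3-diol F4.
- Isovaleryl chloride with 2,4,6-collidine at −78 °C acylates the primary hydroxyl to give (2S,3R)-2-[2-(benzyloxy)-5-bromo-3-methoxyphenyl]-3-[4-(benzyloxy)-3-methoxyphenyl]-3-hydroxypropyl 3-methylbutanoate F5.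
- The Heck reaction of step 10 gives (2S,3R)-2-{2-(benzyloxy)-5-[(E)-3,3-diethoxyprop-1-enyl]-3-methoxyphenyl}-3-[4-(benzyloxy)-3-methoxyphenyl]-3-hydroxypropyl 3-methylbutanoate F6. Acid hydrolysis then gives (2S,3R)-2-{2-(benzyloxy)-3-methoxy-5-[(E)-3-oxoprop-1-enyl]phenyl}-3-[4-(benzyloxy)-3-methoxyphenyl]-3-hydroxypropyl 3-methylbutanoate F7.
- BCl3 with pentamethylbenzene frees the phenols to give (2S,3R)-3-hydroxy-2-{2-hydroxy-3-methoxy-5-[(E)-3-oxoprop-1-enyl]phenyl}-3-(4-hydroxy-3-methoxyphenyl)propyl 3-methylbutanoate F8.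
- With a trace of acid (CF3CO2H, CH2Cl2, 0 °C) F8 should lose water to quinone methide 25, which closes to 26 as in step 12.

Step 11 (debenzylation beside the enal). What may go wrong: Lewis acid activation of the enal, leading to Friedel–Crafts addition of the scavenger or oligomerization, or incomplete cleavage of the hindered ring A benzyl ether.

The fallback sets out from 20 and comes back at 26. It changes the order so that the enal is installed only after debenzylation and ring closure.
- BCl3 with pentamethylbenzene converts 20 into (S)-2-(5-bromo-2-hydroxy-3-methoxyphenyl)-3-(4-hydroxy-3-methoxyphenyl)propyl 3-methylbutanoate F9.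
- DDQ as in step 12 gives (S)-2-(5-bromo-2-hydroxy-3-methoxyphenyl)-3-(3-methoxy-4-oxocyclohexa-2,5-dien-1-ylidene)propyl 3-methylbutanoate F10, which closes to [(2R,3S)-5-bromo-2-(4-hydroxy-3-methoxyphenyl)-7-methoxy-2,3-dihydrobenzofuran-3-yl]methyl 3-methylbutanoate F11.
- Suzuki–Miyaura coupling with commercially available (E)-2-(3,3-diethoxyprop-1-enyl)-4,4,5,5-tetramethyl-1,3,2-dioxaborolane (PdCl2(dppf), K3PO4, dioxane/H2O, 60 °C) gives [(2R,3S)-5-[(E)-3,3-diethoxyprop-1-enyl]-2-(4-hydroxy-3-methoxyphenyl)-7-methoxy-2,3-dihydrobenzofuran-3-yl]methyl 3-methylbutanoate F12.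
- Dilute HCl in THF then gives 26.

Step 10 (Heck reaction). What may go wrong: β-hydride elimination toward the acetal carbon, which after work-up gives the saturated ester; hydrodebromination; or slow oxidative addition into the electron-rich aryl bromide.

The fallback sets out from 20 and comes back at 22. Suzuki–Miyaura coupling of 20 with the same (E)-2-(3,3-diethoxyprop-1-enyl)-4,4,5,5-tetramethyl-1,3,2-dioxaborolane (PdCl2(dppf), K3PO4, dioxane/H2O, 80 °C) fixes regiochemistry and alkene geometry in the reagent and gives acetal 22, which is hydrolysed to 23 as before. No compound outside the compound list arises (F0).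

**Further compounds**

F1 | step 12 | (R)-4-benzyl-3-{2-[2-(benzyloxy)-5-bromo-3-methoxyphenyl]acetyl}oxazolidin-2-one | COc1cc(Br)cc(CC(=O)N2C(=O)OC[C@H]2Cc2ccccc2)c1OCc1ccccc1
F2 | step 12 | dibutylboron (Z)-enolate of F1 | CCCCB(CCCC)O/C(=C\c1cc(Br)cc(OC)c1OCc1ccccc1)N1C(=O)OC[C@H]1Cc1ccccc1
F3 | step 12 | (R)-4-benzyl-3-{(2R,3R)-2-[2-(benzyloxy)-5-bromo-3-methoxyphenyl]-3-[4-(benzyloxy)-3-methoxyphenyl]-3-hydroxypropanoyl}oxazolidin-2-one | COc1cc([C@H](O)[C@H](C(=O)N2C(=O)OC[C@H]2Cc2ccccc2)c2cc(Br)cc(OC)c2OCc2ccccc2)ccc1OCc1ccccc1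
F4 | step 12 | (1R,2S)-2-[2-(benzyloxy)-5-bromo-3-methoxyphenyl]-1-[4-(benzyloxy)-3-methoxyphenyl]propane-1,3-diol | COc1cc([C@H](O)[C@H](CO)c2cc(Br)cc(OC)c2OCc2ccccc2)ccc1OCc1ccccc1
F5 | step 12 | (2S,3R)-2-[2-(benzyloxy)-5-bromo-3-methoxyphenyl]-3-[4-(benzyloxy)-3-methoxyphenyl]-3-hydroxypropyl 3-methylbutanoate | COc1cc([C@H](O)[C@H](COC(=O)CC(C)C)c2cc(Br)cc(OC)c2OCc2ccccc2)ccc1OCc1ccccc1
F6 | step 12 | (2S,3R)-2-{2-(benzyloxy)-5-[(E)-3,3-diethoxyprop-1-enyl]-3-methoxyphenyl}-3-[4-(benzyloxy)-3-methoxyphenyl]-3-hydroxypropyl 3-methylbutanoate | COc1cc([C@H](O)[C@H](COC(=O)CC(C)C)c2cc(/C=C/C(OCC)OCC)cc(OC)c2OCc2ccccc2)ccc1OCc1ccccc1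
F7 | step 12 | (2S,3R)-2-{2-(benzyloxy)-3-methoxy-5-[(E)-3-oxoprop-1-enyl]phenyl}-3-[4-(benzyloxy)-3-methoxyphenyl]-3-hydroxypropyl 3-methylbutanoate | COc1cc([C@H](O)[C@H](COC(=O)CC(C)C)c2cc(/C=C/C=O)cc(OC)c2OCc2ccccc2)ccc1OCc1ccccc1
F8 | step 12 | (2S,3R)-3-hydroxy-2-{2-hydroxy-3-methoxy-5-[(E)-3-oxoprop-1-enyl]phenyl}-3-(4-hydroxy-3-methoxyphenyl)propyl 3-methylbutanoate | COc1cc([C@H](O)[C@H](COC(=O)CC(C)C)c2cc(/C=C/C=O)cc(OC)c2O)ccc1O
F0 | step 10 | none | none
F9 | step 11 | (S)-2-(5-bromo-2-hydroxy-3-methoxyphenyl)-3-(4-hydroxy-3-methoxyphenyl)propyl 3-methylbutanoate | COc1cc(C[C@H](COC(=O)CC(C)C)c2cc(Br)cc(OC)c2O)ccc1O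
F10 | step 11 | (S)-2-(5-bromo-2-hydroxy-3-methoxyphenyl)-3-(3-methoxy-4-oxocyclohexa-2,5-dien-1-ylidene)propyl 3-methylbutanoate | COC1=CC(=C[C@H](COC(=O)CC(C)C)c2cc(Br)cc(OC)c2O)C=CC1=O
F11 | step 11 | [(2R,3S)-5-bromo-2-(4-hydroxy-3-methoxyphenyl)-7-methoxy-2,3-dihydrobenzofuran-3-yl]methyl 3-methylbutanoate | COc1cc([C@@H]2Oc3c(OC)cc(Br)cc3[C@H]2COC(=O)CC(C)C)ccc1O
F12 | step 11 | [(2R,3S)-5-[(E)-3,3-diethoxyprop-1-enyl]-2-(4-hydroxy-3-methoxyphenyl)-7-methoxy-2,3-dihydrobenzofuran-3-yl]methyl 3-methylbutanoate | COc1cc([C@@H]2Oc3c(OC)cc(/C=C/C(OCC)OCC)cc3[C@H]2COC(=O)CC(C)C)ccc1O
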